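Ring A is cut at the C4a–C5 bond. Carbons C5–C8, with O at C5 and C8 (a para-hydroquinone), OMe at C7 and H at C6, are supplied by a squarate-derived 4-hydroxy-3-methoxycyclobutenone. C4a and C8a are the unsubstituted C5=C6 alkene of a preformed 2-aryl-3-methoxy-4-pyranone (rings C and B). In one thermal operation the four-membered ring opens to a dienylketene and recloses onto that alkene, so the fully substituted hydroquinone ring A appears with the C4a–C5 bond. The precursor is the tertiary carbinol made by adding the C6-lithiated pyranone to methyl semisquarate; the pyranone comes from 3-bromofuran and the tribenzylated aldehyde, and hydrogenolysis ends the route.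

Key step: step 7

Remark (stereochemistry): the target has no stereogenic element, so the single enantiomer asked for is simply the constitution drawn; the racemic centres that appear in 4, 5, 9, 12 and 14 are all destroyed on the way.

Remark (design): oxidative ring expansion of a plain furyl carbinol stops one oxidation level short of a 3-hydroxy-4-pyranone, and a second equivalent of free halogen would attack the electron-rich B ring. The halogen is therefore carried in on the furan (3-bromofuran) and leaves as bromide in step 3.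

Step 1
Reactants: 1 3-bromofuran; 2 3,4,5-tris(benzyloxy)benzaldehyde
Product: 4 (3-bromofuran-2-yl)[3,4,5-tris(benzyloxy)phenyl]methanol (racemic), via 3-bromo-2-furyllithium 3 (not isolated)
Conditions: LDA, THF, −78 °C; then 2, −78 °C; aq. NH4Cl
Reagents that add atoms: none
Why: Lithium diisopropylamide removes the C2 proton of 3-bromofuran (acidified by both O and Br) without touching the C–Br bond, and the furyllithium adds to the aldehyde in a plain 1,2-carbonyl addition; the carbinol centre forms racemic and is erased in step 3.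

Step 2
Reactants: 4 (3-bromofuran-2-yl)[3,4,5-tris(benzyloxy)phenyl]methanol
Product: 5 4-bromo-6-hydroxy-2-[3,4,5-tris(benzyloxy)phenyl]-2H-pyran-3(6H)-one (racemic, mixture of C2/C6 diastereomers)
Conditions: NBS (1.0 equiv), NaHCO3, THF–H2O 4:1, 0 °C
Reagents that add atoms: water, O
Why: Achmatowicz rearrangement, in which bromonium attack at the free furan α-position, hydrolytic opening to the cis-ene-dione and hemiacetal closure by the carbinol oxygen give the pyranone, the furan being far more nucleophilic than the benzyloxyarene and the ring bromine ending at C4 where step 3 needs a leaving group; the C2 and C6 centres form unselectively and both vanish in step 3.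

Step 3
Reactants: 5 4-bromo-6-hydroxy-2-[3,4,5-tris(benzyloxy)phenyl]-2H-pyran-3(6H)-one
Product: 6 3-hydroxy-2-[3,4,5-tris(benzyloxy)phenyl]-4H-pyran-4-one
Conditions: 2 M aq. HCl–1,4-dioxane 1:4, 80 °C
Reagents that add atoms: water, O
Why: Acid-mediated vinylogous hydrolysis known for 4-halo-6-hydroxy-2H-pyran-3(6H)-ones, in which loss of the anomeric hydroxyl gives a hydroxypyrylium-type cation, water adds at C4, bromide leaves and the resulting 3,4-dione enolises toward C2 to the γ-pyrone, so the required oxidation level is reached with no free halogen near ring B.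

Step 4
Reactants: 6 3-hydroxy-2-[3,4,5-tris(benzyloxy)phenyl]-4H-pyran-4-one
Product: 7 3-methoxy-2-[3,4,5-tris(benzyloxy)phenyl]-4H-pyran-4-one
Conditions: MeI, K2CO3, acetone, 50 °C
Reagents that add atoms: iodomethane, CI
Why: Williamson O-alkylation (SN2 on iodomethane) of the acidic enolic 3-hydroxyl, the only protic site in 6.

Step 5
Reactants: 8 dimethyl squarate
Product: 10 3-methoxycyclobut-3-ene-1,2-dione, via 4-hydroxy-2,3-dimethoxycyclobut-2-en-1-one 9 (not isolated)
Conditions: LiAlH(Ot-Bu)3 (1.0 equiv), THF, −78 → −20 °C; 1 M HCl work-up; then conc. HCl (cat.), CH2Cl2, rt; used freshly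
Reagents that add atoms: water, O
Why: The hindered alkoxyaluminium hydride adds once to a squarate carbonyl (1,2-reduction), and acid then ionises the carbinol to a methoxy-stabilised cyclobutenyl cation whose hydrolysis expels methanol, the standard entry to 3-alkoxycyclobutene-1,2-diones; the centre of 9 is lost.

Step 6
Reactants: 7 3-methoxy-2-[3,4,5-tris(benzyloxy)phenyl]-4H-pyran-4-one; 10 3-methoxycyclobut-3-ene-1,2-dione
Product: 12 4-hydroxy-3-methoxy-4-{5-methoxy-4-oxo-6-[3,4,5-tris(benzyloxy)phenyl]-4H-pyran-2-yl}cyclobut-2-en-1-one (racemic), via 6-lithiated pyranone 11 (not isolated)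
Conditions: TMPH, n-BuLi (→ LiTMP), THF, −78 °C, 15 min; cannulate into 10 (1.3 equiv), THF, −78 °C; aq. NH4Cl at −78 °C; Et3N-deactivated silica
Reagents that add atoms: none
Why: Directed deprotonation of the γ-pyrone CH next to the ring oxygen by a hindered lithium amide (as known for C2 of chromones) is followed by 1,2-addition to the C2 carbonyl of 10, the ketone-like one beside the methoxy carbon (C1 is a deactivated vinylogous ester), which puts OMe next to the carbinol as needed for C7/C8; the carbinol centre forms racemic and is erased in step 7.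

Step 7
Reactants: 12 4-hydroxy-3-methoxy-4-{5-methoxy-4-oxo-6-[3,4,5-tris(benzyloxy)phenyl]-4H-pyran-2-yl}cyclobut-2-en-1-one
Product: 15 5,8-dihydroxy-3,7-dimethoxy-2-[3,4,5-tris(benzyloxy)phenyl]-4H-chromen-4-one, via dienylketene 13 (not isolated), via ring-closed keto tautomer 14 (not isolated)
Conditions: toluene (degassed, 0.01 M), reflux (110 °C), Ar; concentrated and handled under Ar
Reagents that add atoms: none
Why: Heat breaks the C1–C4 bond of the cyclobutenone in a conrotatory 4π opening in which the donor hydroxyl rotates outward, so the pyranonyl group lies cis to the ketene arm in 13; the ketene carbon then bonds to pyranone C5 (the nucleophilic α-carbon of the vinylogous ester, future C4a), and dienone 14 enolises at once because its C4a–H sits between two carbonyls. The closest known reaction type is the thermal ring expansion of 4-alkenyl- and 4-(hetero)aryl-4-hydroxycyclobutenones to hydroquinones (Moore rearrangement), here with a γ-pyrone C=C as the 2π partner. The one ring closed is the six-membered carbocycle A, by a 6π electrocyclisation of the dienylketene that forms the C4a–C5 bond. No stereocentre has to be controlled: the carbinol centre of 12 becomes sp2 C8 and the transient C4a centre of 14 is lost on aromatisation. The step needs outward rotation of OH, secured by its donor character, and closure at the pyranone CH, secured because the only other neighbour of the attachment carbon is the ring oxygen; the O/H/OMe/O pattern on C5–C8 was already locked in step 6.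

Step 8
Reactants: 15 5,8-dihydroxy-3,7-dimethoxy-2-[3,4,5-tris(benzyloxy)phenyl]-4H-chromen-4-one
Product: 16 5,8-dihydroxy-3,7-dimethoxy-2-(3,4,5-trihydroxyphenyl)-4H-chromen-4-one
Conditions: H2 (1 atm), 10% Pd/C, degassed THF–MeOH, rt; filtration and evaporation under Ar
Reagents that add atoms: none
Why: Catalytic hydrogenolysis of the three aryl benzyl ethers under neutral conditions, in which the methyl ethers, the tetrasubstituted enol-ether C2=C3 bond and the chelated carbonyl are inert at 1 atm and room temperature and any quinone formed adventitiously from the hydroquinone is reduced back.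

Compound list
1 | 3-bromofuran | Brc1ccoc1 | starting material
2 | 3,4,5-tris(benzyloxy)benzaldehyde | O=Cc1cc(OCc2ccccc2)c(OCc2ccccc2)c(OCc2ccccc2)c1 | starting material
3 | 3-bromo-2-furyllithium | [Li]c1occc1Br | intermediate (not isolated)
4 | (3-bromofuran-2-yl)[3,4,5-tris(benzyloxy)phenyl]methanol (racemic) | OC(c1occc1Br)c1cc(OCc2ccccc2)c(OCc2ccccc2)c(OCc2ccccc2)c1 | intermediate
5 | 4-bromo-6-hydroxy-2-[3,4,5-tris(benzyloxy)phenyl]-2H-pyran-3(6H)-one (racemic, diastereomer mixture) | OC1OC(c2cc(OCc3ccccc3)c(OCc3ccccc3)c(OCc3ccccc3)c2)C(=O)C(Br)=C1 | intermediate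
6 | 3-hydroxy-2-[3,4,5-tris(benzyloxy)phenyl]-4H-pyran-4-one | O=c1ccoc(-c2cc(OCc3ccccc3)c(OCc3ccccc3)c(OCc3ccccc3)c2)c1O | intermediate
7 | 3-methoxy-2-[3,4,5-tris(benzyloxy)phenyl]-4H-pyran-4-one | COc1c(-c2cc(OCc3ccccc3)c(OCc3ccccc3)c(OCc3ccccc3)c2)occc1=O | intermediate
8 | dimethyl squarate (3,4-dimethoxycyclobut-3-ene-1,2-dione) | COC1=C(OC)C(=O)C1=O | starting material
9 | 4-hydroxy-2,3-dimethoxycyclobut-2-en-1-one (racemic) | COC1=C(OC)C(=O)C1O | intermediate (not isolated)
10 | 3-methoxycyclobut-3-ene-1,2-dione (methyl semisquarate) | COC1=CC(=O)C1=O | intermediate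
11 | {5-methoxy-4-oxo-6-[3,4,5-tris(benzyloxy)phenyl]-4H-pyran-2-yl}lithium | [Li]c1cc(=O)c(OC)c(-c2cc(OCc3ccccc3)c(OCc3ccccc3)c(OCc3ccccc3)c2)o1 | intermediate (not isolated)
12 | 4-hydroxy-3-methoxy-4-{5-methoxy-4-oxo-6-[3,4,5-tris(benzyloxy)phenyl]-4H-pyran-2-yl}cyclobut-2-en-1-one (racemic) | COC1=CC(=O)C1(O)c1cc(=O)c(OC)c(-c2cc(OCc3ccccc3)c(OCc3ccccc3)c(OCc3ccccc3)c2)o1 | intermediate
13 | (3Z)-4-hydroxy-3-methoxy-4-{5-methoxy-4-oxo-6-[3,4,5-tris(benzyloxy)phenyl]-4H-pyran-2-yl}buta-1,3-dien-1-one (dienylketene) | O=C=C/C(OC)=C(/O)c1cc(=O)c(OC)c(-c2cc(OCc3ccccc3)c(OCc3ccccc3)c(OCc3ccccc3)c2)o1 | intermediate (not isolated)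
14 | 8-hydroxy-3,7-dimethoxy-2-[3,4,5-tris(benzyloxy)phenyl]-4aH-chromene-4,5-dione (racemic at C4a) | COC1=CC(=O)C2C(=O)C(OC)=C(c3cc(OCc4ccccc4)c(OCc4ccccc4)c(OCc4ccccc4)c3)OC2=C1O | intermediate (not isolated)
15 | 5,8-dihydroxy-3,7-dimethoxy-2-[3,4,5-tris(benzyloxy)phenyl]-4H-chromen-4-one | COc1cc(O)c2c(=O)c(OC)c(-c3cc(OCc4ccccc4)c(OCc4ccccc4)c(OCc4ccccc4)c3)oc2c1O | intermediate
16 | 5,8-dihydroxy-3,7-dimethoxy-2-(3,4,5-trihydroxyphenyl)-4H-chromen-4-one | COc1cc(O)c2c(=O)c(OC)c(-c3cc(O)c(O)c(O)c3)oc2c1O | target

Total step count: 8. Longest linear sequence: 7 (steps 1–4, 6, 7, 8); step 5 is a one-step side branch.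

Steps most likely to fail

Step 7. After ring opening, the ketene may be captured by the free tertiary hydroxyl (lactonisation to a butenolide) or may oligomerise if closure onto the cross-conjugated pyranone alkene is slow, and the free hydroquinone may oxidise during isolation. The fallback sets out from 12 and comes back at 15. The carbinol is first capped (Me3SiCl, Et3N, Et2O, 0 °C) to the silyl ether 3-methoxy-4-{5-methoxy-4-oxo-6-[3,4,5-tris(benzyloxy)phenyl]-4H-pyran-2-yl}-4-(trimethylsilyloxy)cyclobut-2-en-1-one F1, which removes the hydroxyl that can intercept the ketene. Thermolysis of F1 in toluene or p-xylene should then end at the mono-silylated, far less oxidisable hydroquinone 5-hydroxy-3,7-dimethoxy-2-[3,4,5-tris(benzyloxy)phenyl]-8-(trimethylsilyloxy)-4H-chromen-4-one F2. Buffered fluoride (TBAF/AcOH, THF, 0 °C) returns to 15.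

Step 6. Proton removal may occur at the wrong site (C5 next to the carbonyl, or the benzyloxyaryl ring), the lithiated pyrone may fragment before it is trapped, or it may add in conjugate fashion to the dione. The fallback sets out from 7 and comes back at 12. C–H zincation with a TMP–zinc amide, under the Lewis-acid-free conditions known to metalate chromones next to the ring oxygen, should give chlorido{5-methoxy-4-oxo-6-[3,4,5-tris(benzyloxy)phenyl]-4H-pyran-2-yl}zinc F3. Iodine converts it into the isolable 6-iodo-3-methoxy-2-[3,4,5-tris(benzyloxy)phenyl]-4H-pyran-4-one F4, so the regiochemistry can be secured before the dione is committed. Iodine–magnesium exchange (i-PrMgCl·LiCl, THF, −78 °C) then gives the softer nucleophile chlorido{5-methoxy-4-oxo-6-[3,4,5-tris(benzyloxy)phenyl]-4H-pyran-2-yl}magnesium F5, which is added to 10 at −78 °C and quenched cold to give 12.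

Step 3. Acid may drive dehydration to an oxidopyrylium species that dimerises, or may strip benzyl ethers before water has displaced bromide at C4. The fallback sets out from 2 and comes back at 6, bypassing steps 1–3. A Lewis-acid-promoted hetero-Diels–Alder reaction of 2 with (E)-1-methoxy-3-(trimethylsilyloxy)buta-1,3-diene (BF3·OEt2, CH2Cl2, −78 °C; then TFA) should give 2-[3,4,5-tris(benzyloxy)phenyl]-2,3-dihydro-4H-pyran-4-one F6. α-Hydroxylation at C3 (LiHMDS, then 3-phenyl-2-(phenylsulfonyl)oxaziridine, THF, −78 °C) gives the acyloin 3-hydroxy-2-[3,4,5-tris(benzyloxy)phenyl]-2,3-dihydro-4H-pyran-4-one F7. Swern oxidation of its secondary alcohol leads to 6, because the diketone formed exists as the enolised γ-pyrone.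

Further compounds
F1 | step 7 | 3-methoxy-4-{5-methoxy-4-oxo-6-[3,4,5-tris(benzyloxy)phenyl]-4H-pyran-2-yl}-4-(trimethylsilyloxy)cyclobut-2-en-1-one (racemic) | COC1=CC(=O)C1(O[Si](C)(C)C)c1cc(=O)c(OC)c(-c2cc(OCc3ccccc3)c(OCc3ccccc3)c(OCc3ccccc3)c2)o1
F2 | step 7 | 5-hydroxy-3,7-dimethoxy-2-[3,4,5-tris(benzyloxy)phenyl]-8-(trimethylsilyloxy)-4H-chromen-4-one | COc1cc(O)c2c(=O)c(OC)c(-c3cc(OCc4ccccc4)c(OCc4ccccc4)c(OCc4ccccc4)c3)oc2c1O[Si](C)(C)C
F3 | step 6 | chlorido{5-methoxy-4-oxo-6-[3,4,5-tris(benzyloxy)phenyl]-4H-pyran-2-yl}zinc | Cl[Zn]c1cc(=O)c(OC)c(-c2cc(OCc3ccccc3)c(OCc3ccccc3)c(OCc3ccccc3)c2)o1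
F4 | step 6 | 6-iodo-3-methoxy-2-[3,4,5-tris(benzyloxy)phenyl]-4H-pyran-4-one | COc1c(-c2cc(OCc3ccccc3)c(OCc3ccccc3)c(OCc3ccccc3)c2)oc(I)cc1=O
F5 | step 6 | chlorido{5-methoxy-4-oxo-6-[3,4,5-tris(benzyloxy)phenyl]-4H-pyran-2-yl}magnesium | Cl[Mg]c1cc(=O)c(OC)c(-c2cc(OCc3ccccc3)c(OCc3ccccc3)c(OCc3ccccc3)c2)o1
F6 | step 3 | 2-[3,4,5-tris(benzyloxy)phenyl]-2,3-dihydro-4H-pyran-4-one (racemic) | O=C1CC(c2cc(OCc3ccccc3)c(OCc3ccccc3)c(OCc3ccccc3)c2)OC=C1
F7 | step 3 | 3-hydroxy-2-[3,4,5-tris(benzyloxy)phenyl]-2,3-dihydro-4H-pyran-4-one (racemic, diastereomer mixture) | O=C1C=COC(c2cc(OCc3ccccc3)c(OCc3ccccc3)c(OCc3ccccc3)c2)C1O
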